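**Retrosynthetic overview**
- The target is reached by global hydrogenolysis (fourteen benzyl ethers and a C8–Br blocking group) of the perbenzylated bis-gallate, which comes from double esterification of the dimeric 3,3'-diol.
- Key disconnection: the interflavan C4–C6 bond, made with reversed polarity. Upper C4, normally the cationic centre, acts as a donor: a β-titanoxy benzylic radical from a 3α,4α-epoxide opened by (C5H5)2TiCl (trivalent titanium), a homoenolate-type equivalent of the ring A quinone methide. Lower C6 acts as the acceptor (aryl iodide on nickel).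
- The aryl group enters C4 last, trans to O3; the C3 oxygen stays at the carbinol level throughout, so the 2,3-cis relationship of epicatechin is never re-made.
- The epoxide comes from tetra-O-benzyl-epicatechin by 4β-hydroxylation and Mitsunobu closure; the aryl iodide comes from the same ether by C8 bromination, then C6 iodination.
- No ring of the target is built: rings A, B and C of both units come intact from (−)-epicatechin. The only ring formed is the transient oxirane (step 3), opened in step 6.

Assumption: (−)-epicatechin and 3,4,5-tris(benzyloxy)benzoic acid are bought; α/β refer to the usual flavan drawing (2-aryl and 3-OH of epicatechin are α, the interflavan bond is β).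

**Step 1**
Reactants: 1 (−)-epicatechin
Product: 2 5,7,3',4'-tetra-O-benzyl-(−)-epicatechin
Conditions: BnBr (4.4 equiv), K2CO3, DMF, 0 °C to rt
Reagents that add atoms: benzyl bromide, BrCc1ccccc1
Why: Williamson ether synthesis in which the carbonate base alkylates the four phenols but not the secondary 3-OH, and no stereocentre is touched.

**Step 2**
Reactants: 2 5,7,3',4'-tetra-O-benzyl-(−)-epicatechin
Product: 3 5,7,3',4'-tetra-O-benzyl-4β-hydroxy-(−)-epicatechin (2,3-cis-3,4-trans-3,4-diol)
Conditions: DDQ (1.2 equiv), CH2Cl2/H2O 18:1, rt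
Reagents that add atoms: water, O
Why: DDQ benzylic oxidation, in which hydride abstraction from C4 (para to O7, ortho to O5) gives a quinone-methide-type cation that water traps from the β face, anti to the axial 3α-OH and the 2α-aryl group, setting C4 as the 4β-alcohol.

**Step 3**
Reactants: 3 5,7,3',4'-tetra-O-benzyl-4β-hydroxy-(−)-epicatechin
Product: 4 (2R)-5,7,3',4'-tetra-O-benzyl-3α,4α-epoxyflavan
Conditions: PPh3, DIAD, THF, 0 °C; filtered through basic Al2O3 and used at once
Reagents that add atoms: none
Why: Mitsunobu cyclodehydration of a trans-diaxial 1,2-diol, in which the benzylic C4–O–PPh3+ bond ionises and the 3α-oxygen closes on C4 from the α face, so O3 and the C3 configuration are kept and C4 is inverted to the cis-fused 3α,4α-oxirane.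

**Step 4**
Reactants: 2 5,7,3',4'-tetra-O-benzyl-(−)-epicatechin
Product: 5 8-bromo-5,7,3',4'-tetra-O-benzyl-(−)-epicatechin
Conditions: NBS (1.0 equiv), CH2Cl2, −78 °C to rt
Reagents that add atoms: N-bromosuccinimide, O=C1CCC(=O)N1Br
Why: electrophilic aromatic bromination, which in 5,7-di-O-benzyl flavan-3-ols takes place first at C8 of ring A and so blocks that position.

**Step 5**
Reactants: 5 8-bromo-5,7,3',4'-tetra-O-benzyl-(−)-epicatechin
Product: 6 8-bromo-6-iodo-5,7,3',4'-tetra-O-benzyl-(−)-epicatechin
Conditions: NIS (1.1 equiv), TFA (5 mol%), MeCN/CH2Cl2, 0 °C, dark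
Reagents that add atoms: N-iodosuccinimide, O=C1CCC(=O)N1I
Why: electrophilic aromatic iodination at the only free position of ring A (C6, flanked by two benzyloxy groups), which fixes the site of the future interflavan bond.

**Step 6**
Reactants: 4 (2R)-5,7,3',4'-tetra-O-benzyl-3α,4α-epoxyflavan; 6 8-bromo-6-iodo-5,7,3',4'-tetra-O-benzyl-(−)-epicatechin
Product: 7 5,7,3',4'-tetra-O-benzyl-epicatechin-(4β→6)-[8-bromo-5,7,3',4'-tetra-O-benzyl-epicatechin], both 3-OH free
Conditions: NiCl2·MeOCH2CH2OMe (15 mol%), 4,4'-di-tert-butyl-2,2'-bipyridine (15 mol%), (C5H5)2TiCl2 (30 mol%), Mn, Et3N·HCl, DMPU/THF, 20 °C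
Reagents that add atoms: none
Why: nickel/titanium dual-catalysed reductive cross-electrophile coupling of an epoxide with an aryl iodide, in which (C5H5)2TiCl (trivalent titanium, from (C5H5)2TiCl2 and Mn) opens 4 homolytically at the benzylic C4–O bond to a β-titanoxy C4 radical (C4 reacting as a donor instead of the usual cation), which is captured by the aryl-nickel iodide formed from 6 at the C–I bond, so that two electrophilic carbons are joined and the aryl group is delivered anti to the bulky 3α-O–Ti group and the 2α-aryl group, setting C4 as 4β while C3 is never touched.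

**Step 7**
Reactants: 7 dimeric 3,3'-diol; 8 3,4,5-tris(benzyloxy)benzoic acid (3 equiv)
Product: 9 bis[3,4,5-tris(benzyloxy)benzoate] of 7 at O3 of both units
Conditions: DCC, DMAP, CH2Cl2, rt
Reagents that add atoms: none
Why: Steglich esterification of both secondary 3-OH groups, an O-acylation that leaves C3 of both units unchanged.

**Step 8**
Reactants: 9 perbenzylated 8-bromo bis-gallate
Product: 10 procyanidin B-5 3,3'-di-O-gallate
Conditions: H2 (1 atm), Pd(OH)2/C, NaOAc, THF/MeOH/H2O, rt
Reagents that add atoms: none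
Why: catalytic hydrogenolysis, which cleaves the fourteen benzyl ethers and, with NaOAc as HBr acceptor, the aryl C–Br bond at C8, while the gallate esters, the interflavan bond and the five stereocentres are not affected.

**Compound list**
1 | (−)-epicatechin, (2R,3R) | O[C@@H]1Cc2c(O)cc(O)cc2O[C@@H]1c1ccc(O)c(O)c1 | starting material
2 | 5,7,3',4'-tetra-O-benzyl-(−)-epicatechin | O[C@@H]1Cc2c(OCc3ccccc3)cc(OCc3ccccc3)cc2O[C@@H]1c1ccc(OCc2ccccc2)c(OCc2ccccc2)c1 | intermediate
3 | 5,7,3',4'-tetra-O-benzyl-4β-hydroxy-(−)-epicatechin, (2R,3R,4S), 3α-OH, 4β-OH | O[C@@H]1[C@@H](O)c2c(OCc3ccccc3)cc(OCc3ccccc3)cc2O[C@@H]1c1ccc(OCc2ccccc2)c(OCc2ccccc2)c1 | intermediate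
4 | (2R)-5,7,3',4'-tetra-O-benzyl-3α,4α-epoxyflavan (oxirane on the face of the 2-aryl group) | O1[C@@H]2[C@H]1c1c(OCc3ccccc3)cc(OCc3ccccc3)cc1O[C@@H]2c1ccc(OCc2ccccc2)c(OCc2ccccc2)c1 | intermediate
5 | 8-bromo-5,7,3',4'-tetra-O-benzyl-(−)-epicatechin | O[C@@H]1Cc2c(OCc3ccccc3)cc(OCc3ccccc3)c(Br)c2O[C@@H]1c1ccc(OCc2ccccc2)c(OCc2ccccc2)c1 | intermediate
6 | 8-bromo-6-iodo-5,7,3',4'-tetra-O-benzyl-(−)-epicatechin | O[C@@H]1Cc2c(OCc3ccccc3)c(I)c(OCc3ccccc3)c(Br)c2O[C@@H]1c1ccc(OCc2ccccc2)c(OCc2ccccc2)c1 | intermediate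
7 | 5,7,3',4'-tetra-O-benzyl-epicatechin-(4β→6)-[8-bromo-5,7,3',4'-tetra-O-benzyl-epicatechin]; upper unit 2α-aryl, 3α-OH, 4β-aryl; both 3-OH free | O[C@@H]1[C@@H](c2c(OCc3ccccc3)c(Br)c3c(c2OCc2ccccc2)C[C@@H](O)[C@@H](c2ccc(OCc4ccccc4)c(OCc4ccccc4)c2)O3)c2c(OCc3ccccc3)cc(OCc3ccccc3)cc2O[C@@H]1c1ccc(OCc2ccccc2)c(OCc2ccccc2)c1 | intermediate
8 | 3,4,5-tris(benzyloxy)benzoic acid | OC(=O)c1cc(OCc2ccccc2)c(OCc2ccccc2)c(OCc2ccccc2)c1 | starting material
9 | 3,3'-bis-O-[3,4,5-tris(benzyloxy)benzoyl] derivative of 7 | O=C(O[C@@H]1[C@@H](c2c(OCc3ccccc3)c(Br)c3c(c2OCc2ccccc2)C[C@@H](OC(=O)c2cc(OCc4ccccc4)c(OCc4ccccc4)c(OCc4ccccc4)c2)[C@@H](c2ccc(OCc4ccccc4)c(OCc4ccccc4)c2)O3)c2c(OCc3ccccc3)cc(OCc3ccccc3)cc2O[C@@H]1c1ccc(OCc2ccccc2)c(OCc2ccccc2)c1)c1cc(OCc2ccccc2)c(OCc2ccccc2)c(OCc2ccccc2)c1 | intermediate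
10 | procyanidin B-5 3,3'-di-O-gallate | O=C(O[C@@H]1[C@@H](c2c(O)cc3c(c2O)C[C@@H](OC(=O)c2cc(O)c(O)c(O)c2)[C@@H](c2ccc(O)c(O)c2)O3)c2c(O)cc(O)cc2O[C@@H]1c1ccc(O)c(O)c1)c1cc(O)c(O)c(O)c1 | target

**Step count and risks**
Total step count: 8. Longest linear sequence: 6 steps (steps 1, 2, 3, 6, 7, 8, or equally 1, 4, 5, 6, 7, 8).

Steps most likely to fail:

Step 6. The aryl iodide carries two ortho benzyloxy groups, so radical capture and reductive elimination at nickel may be slow. Zerovalent nickel may also insert into the C8–Br bond. Epoxide 4 may ionise under the Lewis-acidic salts and oligomerise, or be deoxygenated to the flav-3-ene. The fallback leaves the reductive manifold and makes the same bond by polar epoxide opening. It sets out from epoxide 4 and the non-iodinated bromide 5 (3 equiv) with BF3·OEt2 (0.1 equiv) in CH2Cl2 at −78 °C. The C6–H position of 5 (C8 blocked by bromine) attacks the benzylic C4 of the activated oxirane from the β face in a trans-diaxial opening, and the route is rejoined at 7. This fallback makes no new compound (entry F0), and step 5 is then not needed.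

Step 3. The oxirane of a 5,7-dialkoxy flavan is extremely acid-labile and may not survive isolation. A closure through activation of O3 instead of O4 would invert C3. The fallback avoids the oxirane. From diol 3, Me3SiCl in CH2Cl2 at −40 °C exchanges only the ionisable benzylic 4-OH for chloride (through the cation, trans to the 3-OH) to give 5,7,3',4'-tetra-O-benzyl-4β-chloro-(−)-epicatechin F1. F1 is used at once in a nickel-only reductive benzyl chloride/aryl iodide coupling with 6 (NiBr2·MeOCH2CH2OMe, 4,4'-di-tert-butyl-2,2'-bipyridine, Mn, DMA, 0 °C). The C4 radical is then formed by halogen abstraction instead of epoxide opening and is arylated anti to the free 3α-OH. The route is rejoined at 7.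

Step 2. DDQ can over-oxidise the new, very electron-rich benzylic alcohol to the 4-ketone, and the cation can attack ring A of a second molecule. The fallback traps the cation with a carboxylic acid instead of water. From 2, DDQ and AcOH (5 equiv) in CH2Cl2 give 5,7,3',4'-tetra-O-benzyl-4β-acetoxy-(−)-epicatechin F2, which DDQ does not oxidise further. K2CO3 (0.2 equiv) in MeOH/THF at 0 °C then removes the acetyl group by transesterification at the acyl carbon, so the C4–O bond and the 4β configuration are kept. The route is rejoined at 3.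

**Further compounds**
F0 | step 6 | none | none
F1 | step 3 | 5,7,3',4'-tetra-O-benzyl-4β-chloro-(−)-epicatechin | O[C@@H]1[C@@H](Cl)c2c(OCc3ccccc3)cc(OCc3ccccc3)cc2O[C@@H]1c1ccc(OCc2ccccc2)c(OCc2ccccc2)c1
F2 | step 2 | 5,7,3',4'-tetra-O-benzyl-4β-acetoxy-(−)-epicatechin | O[C@@H]1[C@@H](OC(C)=O)c2c(OCc3ccccc3)cc(OCc3ccccc3)cc2O[C@@H]1c1ccc(OCc2ccccc2)c(OCc2ccccc2)c1
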